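**Plan**

- Cuts: the two angelate C–O bonds; the 1,10-oxirane back to the Z-C1=C10 olefin; the ten-membered ring at C9–C10 (primary iodide + Z-alkenyl iodide); the lactone C8–O bond; and C6–C7 (allylboration). This leaves an epoxy aldehyde (C1–C6, C10, C14, C15) from geranyl acetate and an allylboronate (C7–C9, C11, C12).
- Forward order: Z-alkenyl iodide and the 4,5-oxirane are set on the chain; allylboration joins the fragments; the butanolide (C7–C8–O–C12–C11) is closed and C11 made quaternary; then the C1–C10 carbocycle is closed; desilylation, double angeloylation and 1,10-epoxidation finish.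
- Enabling feature: C9 is a CH2 next to the lactone-oxygen-bearing C8, so it can be carried as the primary iodide of a 5-(iodomethyl)butanolide and used as a radical. C10 is the methyl-bearing sp2 carbon of the Z-olefin behind the cis-1,10-oxirane, available as a geometrically defined alkenyl iodide.
- Stereochemistry: C4/C5 from Sharpless epoxidation (catalyst); C6/C7 from a matched, Felkin-type anti-allylboration; C8 from hydroxyl-directed epoxidation followed by invertive lactonisation; C11 from enolate methylation anti to the C7 branch; C1/C10 from outer-face epoxidation of the macrocyclic Z-olefin.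

Key step: step 15

Remark (assumption): locants follow germacrane numbering (ring C1–C10, Me-14 on C10, Me-15 on C4, C11(C13)–C12 on C7, lactone C12(=O)–O–C8, angelates on O-6 and O-11); geranyl acetate and racemic methyl 3-hydroxypent-4-enoate are taken as commercial.

**Route**

Step 1
Reactants: 1 geranyl acetate
Product: 3 (2E)-3-methyl-6-oxohex-2-en-1-yl acetate, via ozonide 2 (not isolated)
Conditions: O3 (1 equiv), CH2Cl2, pyridine, −78 °C; then Me2S, −78 °C to rt
Reagents that add atoms: ozone, [O-][O+]=O
Why: Ozonolysis, in which the electron-rich 6,7-olefin reacts much faster than the 2,3-olefin deactivated by the allylic acetate, and reductive work-up of the ozonide gives the aldehyde without touching the 2E geometry.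

Step 2
Reactants: 3 (2E)-3-methyl-6-oxohex-2-en-1-yl acetate
Product: 4 (2E,6Z)-7-iodo-3-methylocta-2,6-dien-1-yl acetate
Conditions: EtPPh3I, n-BuLi, THF, 0 °C; I2, −78 °C; NaHMDS, −20 °C; then 3, −78 °C
Reagents that add atoms: ethyltriphenylphosphonium iodide, CC[P+](c1ccccc1)(c1ccccc1)c1ccccc1.[I-]; iodine, II
Why: Wittig olefination with the α-iodo ylide (Stork–Zhao type), in which the unstabilised ylide should give the kinetic cis-oxaphosphetane so that iodine and the chain end up cis, i.e. the Z-alkenyl iodide that fixes the later C1=C10 geometry.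

Step 3
Reactants: 4 (2E,6Z)-7-iodo-3-methylocta-2,6-dien-1-yl acetate
Product: 5 (2E,6Z)-7-iodo-3-methylocta-2,6-dien-1-ol
Conditions: K2CO3 (cat.), MeOH, 0 °C to rt
Reagents that add atoms: none
Why: Base-catalysed transesterification of the acetate, to which the alkenyl iodide and both olefins are inert.

Step 4
Reactants: 5 (2E,6Z)-7-iodo-3-methylocta-2,6-dien-1-ol
Product: 6 [(2S,3S)-3-[(3Z)-4-iodopent-3-en-1-yl]-3-methyloxiran-2-yl]methanol
Conditions: Ti(OiPr)4 (10 mol %), L-(+)-diethyl tartrate (12 mol %), t-BuOOH, 4 Å molecular sieves, CH2Cl2, −20 °C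
Reagents that add atoms: tert-butyl hydroperoxide, CC(C)(C)OO
Why: Sharpless asymmetric epoxidation, in which the L-(+)-tartrate catalyst should deliver oxygen to the face of the E-allylic alcohol that gives the (2S,3S)-epoxy alcohol (C4 and C5 of the target), and only the allylic olefin reacts.

Step 5
Reactants: 6 [(2S,3S)-3-[(3Z)-4-iodopent-3-en-1-yl]-3-methyloxiran-2-yl]methanol
Product: 7 (2R,3S)-3-[(3Z)-4-iodopent-3-en-1-yl]-3-methyloxirane-2-carbaldehyde
Conditions: SO3·pyridine, DMSO, i-Pr2NEt, CH2Cl2, 0 °C
Reagents that add atoms: none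
Why: Parikh–Doering oxidation, mild and non-acidic, so the oxirane and its α-stereocentre (C5) should survive.

Step 6
Reactants: 8 methyl 3-hydroxypent-4-enoate (racemic)
Product: 9 methyl (3E)-5-(4,4,5,5-tetramethyl-1,3,2-dioxaborolan-2-yl)pent-3-enoate
Conditions: B2pin2, Pd(MeCN)4(BF4)2 (5 mol %), DMSO/MeOH, 50 °C
Reagents that add atoms: bis(pinacolato)diboron, CC1(C)OB(OC1(C)C)B1OC(C)(C)C(C)(C)O1
Why: Palladium-catalysed direct borylation of an allylic alcohol through an η3-allyl intermediate, which should place boron on the unsubstituted terminus and give the more stable E-olefin, so the carbinol stereocentre of 8 is irrelevant.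

Step 7
Reactants: 7 (2R,3S)-3-[(3Z)-4-iodopent-3-en-1-yl]-3-methyloxirane-2-carbaldehyde; 9 methyl (3E)-5-(4,4,5,5-tetramethyl-1,3,2-dioxaborolan-2-yl)pent-3-enoate
Product: 11 methyl (3S,4S)-3-ethenyl-4-hydroxy-4-[(2S,3S)-3-[(3Z)-4-iodopent-3-en-1-yl]-3-methyloxiran-2-yl]butanoate, via borate ester 10 (not isolated)
Conditions: (S)-TRIP (5 mol %), 4 Å molecular sieves, toluene, −30 °C; then aq. NaHCO3
Reagents that add atoms: none
Why: Chiral-phosphoric-acid-catalysed allylboration through a chair Zimmerman–Traxler transition state, in which the E-γ-substituted boronate gives the 6,7-anti relationship and attack on the Si face of the aldehyde (the face expected from this catalyst enantiomer and also the polar Felkin–Anh face of the α,β-epoxy aldehyde, C5–O anti to the incoming carbon) sets C6 (S) and with it C7.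

Step 8
Reactants: 11 methyl (3S,4S)-3-ethenyl-4-hydroxy-4-[(2S,3S)-3-[(3Z)-4-iodopent-3-en-1-yl]-3-methyloxiran-2-yl]butanoate
Product: 12 the 8,9-epoxide of 11, methyl (3R,4S)-4-hydroxy-4-[(2S,3S)-3-[(3Z)-4-iodopent-3-en-1-yl]-3-methyloxiran-2-yl]-3-[(2R)-oxiran-2-yl]butanoate (new C8–O bond 1,3-syn to O-6)
Conditions: VO(acac)2 (5 mol %), t-BuOOH, CH2Cl2, 0 °C to rt
Reagents that add atoms: tert-butyl hydroperoxide, CC(C)(C)OO
Why: Hydroxyl-directed epoxidation of a homoallylic alcohol, in which the chair-like vanadate transition state with the C5 and C11 branches equatorial should deliver oxygen to C8 1,3-syn to O-6, i.e. with the configuration opposite to the lactone C8–O bond of the target, as step 10 requires, while the electron-poor alkenyl iodide is left alone.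

Step 9
Reactants: 12 the 8,9-epoxide of 11
Product: 13 the 6-O-tert-butyldimethylsilyl ether of 12
Conditions: TBSOTf, 2,6-lutidine, CH2Cl2, −78 °C
Reagents that add atoms: tert-butyldimethylsilyl trifluoromethanesulfonate, CC(C)(C)[Si](C)(C)OS(=O)(=O)C(F)(F)F
Why: Low-temperature silylation of the hindered secondary alcohol with a silyl triflate and excess hindered base, which blocks O-6 against lactonisation onto C12 and against the bases used later.

Step 10
Reactants: 13 the 6-O-tert-butyldimethylsilyl ether of 12
Product: 15 the 8,12-lactone (4S,5S)-4-[(S)-(tert-butyldimethylsilyloxy){(2S,3S)-3-[(3Z)-4-iodopent-3-en-1-yl]-3-methyloxiran-2-yl}methyl]-5-(hydroxymethyl)oxolan-2-one (C6 branch and C9 trans on the ring), via epoxy acid 14 (not isolated)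
Conditions: LiOH, THF/H2O, 0 °C to rt; then AcOH to pH 5, rt
Reagents that add atoms: lithium hydroxide, [Li+].[OH-] (its oxygen ends in the lactone carboxyl)
Why: Saponification followed by 5-exo-tet opening of the terminal oxirane at C8 by the C12 carboxyl (γ,δ-epoxy acid to 5-(hydroxymethyl)butanolide), which inverts C8 and should give the 7,8-trans lactone with the target configuration, the six-membered alternative at C5 of the hindered trisubstituted oxirane being slower.

Step 11
Reactants: 15 the 8,12-lactone with C9–OH
Product: 16 the corresponding 5-(iodomethyl)butanolide (C9–I)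
Conditions: I2, PPh3, imidazole, CH2Cl2, 0 °C
Reagents that add atoms: iodine, II
Why: Appel-type iodination of the only free (primary) alcohol, buffered by imidazole so that the oxirane and the silyl ether should survive.

Step 12
Reactants: 16 the 5-(iodomethyl)butanolide
Product: 17 the 11-hydroxy derivative of 16 (OH trans to the C7 side chain)
Conditions: KHMDS, THF, −78 °C; 2-(phenylsulfonyl)-3-phenyloxaziridine, −78 °C; NH4Cl
Reagents that add atoms: 2-(phenylsulfonyl)-3-phenyloxaziridine, O=S(=O)(c1ccccc1)N1OC1c1ccccc1
Why: Davis oxidation of the potassium lactone enolate, where oxygen is expected to enter trans to the C7 branch but the C11 configuration made here is of no consequence because C11 is planarised again in step 14.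

Step 13
Reactants: 17 the 11-hydroxy derivative of 16
Product: 18 the 11-O-triethylsilyl ether of 17
Conditions: TESOTf, 2,6-lutidine, CH2Cl2, −78 °C
Reagents that add atoms: triethylsilyl trifluoromethanesulfonate, CC[Si](CC)(CC)OS(=O)(=O)C(F)(F)F
Why: Silyl triflate/lutidine silylation of the α-hydroxy lactone, chosen over chloride/imidazole to avoid N-alkylation by the primary iodide.

Step 14
Reactants: 18 the 11-O-triethylsilyl ether of 17
Product: 19 the 11-methyl-11-(triethylsilyloxy) lactone (Me-13 trans, O-11 cis to the C6 branch)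
Conditions: KHMDS, THF, −78 °C; MeI, −78 to −40 °C
Reagents that add atoms: iodomethane, CI
Why: Alkylation of the planar α-silyloxy lactone enolate, which should be methylated on the face anti to the bulky C6 branch on the adjacent C7 (the usual trans-to-β-substituent rule for butanolide enolates), giving the C11 configuration of the target.

Step 15
Reactants: 19 the 11-methyl-11-(triethylsilyloxy) lactone carrying C9–I and the Z-alkenyl iodide
Product: 20 the macrocycle (1(10)Z)-6-O-TBS-11-O-TES-4,5-epoxygermacr-1(10)-en-8,12-olide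
Conditions: NiBr2(dme) (30 mol %), 4,4′-di-tert-butyl-2,2′-bipyridine (30 mol %), Mn powder (4 equiv), DMA, 25 °C, argon, slow addition of 19 (final 2 mM)
Reagents that add atoms: none
Why: Proposed new method: zerovalent nickel inserts into the alkenyl C10–I bond with retention of the Z geometry, a monovalent nickel species abstracts iodine from the primary C9–I bond, the C9 radical is captured by the tethered alkenylnickel, and reductive elimination from trivalent nickel forms C9–C10 while Mn regenerates the low-valent catalyst. The closest known reaction type is the intermolecular nickel-catalysed reductive cross-electrophile coupling of alkenyl or aryl halides with primary alkyl iodides, including β-oxygenated ones made in situ from epoxides; the tether does not change the mechanism, so only the ring size is new. The ten-membered carbocycle closes through an eleven-membered nickelacycle with both olefinic carbons (C1, C10) inside the new ring (endo mode). No stereocentre is created: C8 and the other centres are spectators, and the Z olefin is carried over because oxidative addition and reductive elimination at sp2 carbon are stereoretentive. The step needs cyclisation to beat dimerisation, hydrodehalogenation and β-elimination: the radical (not carbanionic) character of C9 makes the lactone oxygen on C8 a harmless β-substituent, the trans ring fusion keeps H-6 out of reach of a 1,5-hydrogen shift, the rigid trans-butanolide and trans-oxirane leave only the C1–C3 segment free to fold, and slow addition keeps the substrate dilute. The two C–I bonds are told apart by the mechanism itself (two-electron insertion at sp2 carbon, atom abstraction at sp3 carbon).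

Step 16
Reactants: 20 the bis-silylated macrocycle
Product: 21 the 6,11-diol, (1(10)Z)-4,5-epoxy-6,11-dihydroxygermacr-1(10)-en-8,12-olide
Conditions: HF·pyridine, pyridine, THF, 0 °C to rt
Reagents that add atoms: none
Why: Fluoride cleavage of both silyl ethers under buffered, mildly acidic conditions, which trisubstituted oxiranes tolerate and which avoid base-induced acyl migration from O-8 to O-6.

Step 17
Reactants: 21 the 6,11-diol
Product: 22 the 6,11-diangelate, (1(10)Z)-6,11-bis(angeloyloxy)-4,5-epoxygermacr-1(10)-en-8,12-olide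
Conditions: angelic acid, 2,4,6-trichlorobenzoyl chloride, Et3N, toluene, rt, filter; then 21, 80 °C
Reagents that add atoms: angelic acid, C/C=C(/C)C(=O)O (two equivalents incorporated)
Why: Yamaguchi-type esterification with the preformed mixed anhydride of angelic acid, the standard way to make angelates without Z-to-E isomerisation, with heating for the tertiary 11-OH and no stereocentre touched.

Step 18
Reactants: 22 the 6,11-diangelate
Product: 23 the target, (1R,4S,5S,6S,7S,8R,10S,11R)-6,11-bis(angeloyloxy)-1,10:4,5-diepoxygermacran-8,12-olide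
Conditions: mCPBA, NaHCO3, CH2Cl2, 0 °C
Reagents that add atoms: 3-chloroperoxybenzoic acid, OOC(=O)c1cccc(Cl)c1
Why: Prilezhaev epoxidation, in which the trisubstituted ring olefin is far more nucleophilic than the conjugated angelates, the Z geometry gives the cis-oxirane stereospecifically, and the peracid is expected to attack the outer face of the olefin in the ten-membered ring (macrocyclic substrate control), which has to be the face that gives (1R,10S).

**Compound list**

1 | geranyl acetate, (2E)-3,7-dimethylocta-2,6-dien-1-yl acetate | CC(C)=CCC/C(C)=C/COC(C)=O | starting material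
2 | ozonide, (2E)-5-(5,5-dimethyl-1,2,4-trioxolan-3-yl)-3-methylpent-2-en-1-yl acetate | CC1(C)OOC(CC/C(C)=C/COC(C)=O)O1 | intermediate
3 | (2E)-3-methyl-6-oxohex-2-en-1-yl acetate | O=CCC/C(C)=C/COC(C)=O | intermediate
4 | (2E,6Z)-7-iodo-3-methylocta-2,6-dien-1-yl acetate | C/C(I)=C/CC/C(C)=C/COC(C)=O | intermediate
5 | (2E,6Z)-7-iodo-3-methylocta-2,6-dien-1-ol | C/C(I)=C/CC/C(C)=C/CO | intermediate
6 | [(2S,3S)-3-[(3Z)-4-iodopent-3-en-1-yl]-3-methyloxiran-2-yl]methanol | C/C(I)=C/CC[C@]1(C)O[C@H]1CO | intermediate
7 | (2R,3S)-3-[(3Z)-4-iodopent-3-en-1-yl]-3-methyloxirane-2-carbaldehyde | C/C(I)=C/CC[C@]1(C)O[C@H]1C=O | intermediate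
8 | methyl 3-hydroxypent-4-enoate (racemic) | COC(=O)CC(O)C=C | starting material
9 | methyl (3E)-5-(4,4,5,5-tetramethyl-1,3,2-dioxaborolan-2-yl)pent-3-enoate | COC(=O)C/C=C/CB1OC(C)(C)C(C)(C)O1 | intermediate
10 | O-(pinacolboryl) ether of 11 | C/C(I)=C/CC[C@]1(C)O[C@H]1[C@@H](OB2OC(C)(C)C(C)(C)O2)[C@H](C=C)CC(=O)OC | intermediate
11 | methyl (3S,4S)-3-ethenyl-4-hydroxy-4-[(2S,3S)-3-[(3Z)-4-iodopent-3-en-1-yl]-3-methyloxiran-2-yl]butanoate | C/C(I)=C/CC[C@]1(C)O[C@H]1[C@@H](O)[C@H](C=C)CC(=O)OC | intermediate
12 | methyl (3R,4S)-4-hydroxy-4-[(2S,3S)-3-[(3Z)-4-iodopent-3-en-1-yl]-3-methyloxiran-2-yl]-3-[(2R)-oxiran-2-yl]butanoate | C/C(I)=C/CC[C@]1(C)O[C@H]1[C@@H](O)[C@H]([C@@H]2CO2)CC(=O)OC | intermediate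
13 | 6-O-tert-butyldimethylsilyl ether of 12 | C/C(I)=C/CC[C@]1(C)O[C@H]1[C@@H](O[Si](C)(C)C(C)(C)C)[C@H]([C@@H]2CO2)CC(=O)OC | intermediate
14 | epoxy acid from 13 (free C12 carboxylic acid) | C/C(I)=C/CC[C@]1(C)O[C@H]1[C@@H](O[Si](C)(C)C(C)(C)C)[C@H]([C@@H]2CO2)CC(=O)O | intermediate
15 | (4S,5S)-4-[(S)-(tert-butyldimethylsilyloxy){(2S,3S)-3-[(3Z)-4-iodopent-3-en-1-yl]-3-methyloxiran-2-yl}methyl]-5-(hydroxymethyl)oxolan-2-one | C/C(I)=C/CC[C@]1(C)O[C@H]1[C@@H](O[Si](C)(C)C(C)(C)C)[C@H]2CC(=O)O[C@@H]2CO | intermediate
16 | 5-(iodomethyl) analogue of 15 (C9–I) | C/C(I)=C/CC[C@]1(C)O[C@H]1[C@@H](O[Si](C)(C)C(C)(C)C)[C@H]2CC(=O)O[C@@H]2CI | intermediate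
17 | 11-hydroxy derivative of 16 (OH trans to the C7 side chain) | C/C(I)=C/CC[C@]1(C)O[C@H]1[C@@H](O[Si](C)(C)C(C)(C)C)[C@H]2[C@H](O)C(=O)O[C@@H]2CI | intermediate
18 | 11-O-triethylsilyl ether of 17 | C/C(I)=C/CC[C@]1(C)O[C@H]1[C@@H](O[Si](C)(C)C(C)(C)C)[C@H]2[C@H](O[Si](CC)(CC)CC)C(=O)O[C@@H]2CI | intermediate
19 | 11-methyl-11-(triethylsilyloxy) lactone (Me-13 trans, O-11 cis to the C6 branch) | C/C(I)=C/CC[C@]1(C)O[C@H]1[C@@H](O[Si](C)(C)C(C)(C)C)[C@H]2[C@@](C)(O[Si](CC)(CC)CC)C(=O)O[C@@H]2CI | intermediate
20 | (1(10)Z)-6-O-TBS-11-O-TES-4,5-epoxygermacr-1(10)-en-8,12-olide | CC(C)(C)[Si](C)(C)O[C@H]1[C@@H]2[C@@H](C/C(C)=C\CC[C@]3(C)O[C@@H]13)OC(=O)[C@]2(C)O[Si](CC)(CC)CC | intermediate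
21 | (1(10)Z)-4,5-epoxy-6,11-dihydroxygermacr-1(10)-en-8,12-olide | O[C@H]1[C@@H]2[C@@H](C/C(C)=C\CC[C@]3(C)O[C@@H]13)OC(=O)[C@]2(C)O | intermediate
22 | (1(10)Z)-6,11-bis(angeloyloxy)-4,5-epoxygermacr-1(10)-en-8,12-olide | C/C=C(/C)C(=O)O[C@H]1[C@@H]2[C@@H](C/C(C)=C\CC[C@]3(C)O[C@@H]13)OC(=O)[C@]2(C)OC(=O)/C(C)=C\C | intermediate
23 | (1R,4S,5S,6S,7S,8R,10S,11R)-6,11-bis(angeloyloxy)-1,10:4,5-diepoxygermacran-8,12-olide | C/C=C(/C)C(=O)O[C@H]1[C@@H]2[C@@H](C[C@]3(C)O[C@@H]3CC[C@]3(C)O[C@@H]13)OC(=O)[C@]2(C)OC(=O)/C(C)=C\C | target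

**Count and risks**

Total step count: 18. Longest linear sequence: 17 (steps 1–5 and 7–18).

The three steps most likely to fail:

1. Step 15 (ring closure). Oligomerisation, simple reduction of the C9–I bond, or reductive β-elimination that opens the iodomethyl lactone may outrun the ten-membered ring closure. The fallback closes the same bond by two-electron chemistry of known type. It sets out from 19: radical borylation of the primary iodide (B2cat2, DMF, blue light) would give the catechol boronate F1; KHF2 in aqueous MeOH would convert it into the potassium trifluoroborate F2; and an intramolecular B-alkyl Suzuki–Miyaura coupling with the Z-alkenyl iodide (PdCl2(dppf), Cs2CO3, THF/H2O, 60 °C, high dilution) would come back to the route at 20. β-Oxygenated primary alkylboron reagents are established partners in such couplings.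

2. Step 18 (1,10-epoxidation). Facial selectivity may be poor or opposite, because no stereocentre is adjacent to the Z-olefin and the exposed face depends on the ring conformer. The fallback sets out from 22: NBS in aqueous THF at 0 °C would give the bromohydrin F3 (bromonium ion on the face the peracid prefers, water opening at the tertiary C10 from the other side), and DBU in CH2Cl2 would then close the oxirane with inversion at C1. This puts the oxygen on the face opposite to the one reached by direct epoxidation and comes back to the route at 23.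

3. Step 17 (double angeloylation). Acylation of the tertiary, α-carbonyl 11-OH may be sluggish, and prolonged heating may erode the Z geometry of the angelates. The fallback sets out from 21: both hydroxyls would be esterified with the small, ketene-forming 2-[bis(2,2,2-trifluoroethoxy)phosphoryl]propanoic acid (DCC, DMAP, CH2Cl2) to give the bis(phosphonopropionate) F4, and a double Still–Gennari olefination with acetaldehyde (KHMDS, 18-crown-6, THF, −78 °C) would build both Z-2-methylbut-2-enoates in place and come back to the route at 22.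

**Further compounds**

F1 | step 15 | catechol boronate of 19 (C9–B(catecholato) in place of C9–I) | C/C(I)=C/CC[C@]1(C)O[C@H]1[C@@H](O[Si](C)(C)C(C)(C)C)[C@H]2[C@@](C)(O[Si](CC)(CC)CC)C(=O)O[C@@H]2CB1Oc2ccccc2O1
F2 | step 15 | potassium trifluoroborate of 19 (C9–BF3K in place of C9–I) | C/C(I)=C/CC[C@]1(C)O[C@H]1[C@@H](O[Si](C)(C)C(C)(C)C)[C@H]2[C@@](C)(O[Si](CC)(CC)CC)C(=O)O[C@@H]2C[B-](F)(F)F.[K+]
F3 | step 18 | bromohydrin of 22 (1-bromo-10-hydroxy, anti, tertiary OH at C10) | C/C=C(/C)C(=O)O[C@H]1[C@@H]2[C@@H](C[C@](C)(O)[C@@H](Br)CC[C@]3(C)O[C@@H]13)OC(=O)[C@]2(C)OC(=O)/C(C)=C\C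
F4 | step 17 | 6,11-bis{2-[bis(2,2,2-trifluoroethoxy)phosphoryl]propanoate} of 21 (phosphonate α-carbons unassigned) | CC(C(=O)O[C@H]1[C@@H]2[C@@H](C/C(C)=C\CC[C@]3(C)O[C@@H]13)OC(=O)[C@]2(C)OC(=O)C(C)P(=O)(OCC(F)(F)F)OCC(F)(F)F)P(=O)(OCC(F)(F)F)OCC(F)(F)F
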